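## Retrosynthetic overview

1. The butyrolactone ring is finished last by hydrogenating an enol lactone. The spiro C13–O bond (oxolane ring) is made by anodic oxidation of a 3-alkyl-2-silyloxyfuran, trapped by the 9α-hydroxyl.
2. The silyloxyfuran comes from a butenolide made by hydroboration and B-alkyl Suzuki coupling of a 9-vinyl carbinol with 3-bromofuran-2(5H)-one. The carbinol comes from vinyl addition to a C9 ketone.
3. The C9 ketone comes from an enone by hydroxyl-directed hydrogenation (sets C8). Ring A is closed before that by alkylating the enolate of the C19–C20 δ-lactone with a C1–C3 chloropropyl chain (C3–C4 bond, sets C4). The 6β-OH comes from singlet-oxygen oxygenation of a dienol ether.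
4. The δ-lactone comes from hydroboration and oxidative lactonisation of the isopropenyl and hydroxymethyl groups of a 6,6-dialkylated (S)-carvone. C10 is set by the order of the two α′-alkylations; C5 is bought.
5. Ring order: ring B (carvone) → δ-lactone ring → ring A → oxolane and butyrolactone spiro rings.

Assumption: labdane numbering (C1–C20) is used, with α/β as in the usual labdane drawing (C20 on the β face). The SMILES is taken literally, so H-5 is β (rings A/B cis-fused), the 17-methyl is α (8β-H), the oxolane oxygen on C9 is α and C13 is R.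

## Route

**Step 1**
Reactants: 1 (S)-(+)-carvone; 2 1-chloro-3-iodopropane
Product: 4 (5S,6R)-6-(3-chloropropyl)-2-methyl-5-(prop-1-en-2-yl)cyclohex-2-en-1-one, via carvone lithium dienolate 3 (not isolated)
Conditions: LiN(iPr)2, THF, −78 °C; then 2, DMPU, −78 to −20 °C
Reagents that add atoms: 1-chloro-3-iodopropane, ClCCCI
Why: Kinetic α′-deprotonation of the enone and SN2 enolate alkylation at the iodide end only (the chloride survives); the chain enters trans to the isopropenyl group, but this centre is re-formed in step 2.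

**Step 2**
Reactants: 4; 5 paraformaldehyde (cracked to gaseous formaldehyde)
Product: 7 (5R,6S)-6-(3-chloropropyl)-6-(hydroxymethyl)-2-methyl-5-(prop-1-en-2-yl)cyclohex-2-en-1-one, via lithium enolate 6 (not isolated)
Conditions: LiN(iPr)2, THF, −78 °C; CH2O (gas), −78 °C; H2O
Reagents that add atoms: formaldehyde (from 5), C=O
Why: Aldol addition of the tetrasubstituted enolate to monomeric formaldehyde occurs anti to the C5 isopropenyl group, which sets quaternary C10 with CH2OH (C20) trans and the chloropropyl chain (C1–C3) cis to C4.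

**Step 3**
Reactants: 7; 8 hydrogen peroxide
Product: 10 (5R,6S)-6-(3-chloropropyl)-6-(hydroxymethyl)-5-(1-hydroxypropan-2-yl)-2-methylcyclohex-2-en-1-one (both C4 epimers), via bis-boron adduct 9 (not isolated)
Conditions: 9-BBN (2.5 equiv), THF, 0 °C to rt; then 30% H2O2, pH 7 phosphate buffer, 0 °C to rt
Reagents that add atoms: hydrogen peroxide, OO
Why: Anti-Markovnikov hydroboration–oxidation of the 1,1-disubstituted alkene is much faster than attack of 9-BBN on the hindered α-quaternary enone carbonyl; the C4 epimer mixture is erased in step 6.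

**Step 4**
Reactants: 10
Product: 12 (4aR,8aS)-8a-(3-chloropropyl)-4,7-dimethyl-4,4a,5,8a-tetrahydro-1H-isochromene-3,8-dione (trans-fused δ-lactone; both C4 epimers), via lactol 11 (not isolated)
Conditions: TEMPO (0.2 equiv), PhI(OAc)2 (2.5 equiv), CH2Cl2, rt
Reagents that add atoms: none
Why: Oxoammonium oxidation picks the less hindered primary alcohol (C19) over the neopentyl C20–OH, and the aldehyde is trapped as the lactol and oxidised to the δ-lactone (oxidative lactonisation of a 1,5-diol); the fusion is trans because C20 and C4 are trans on ring B.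

**Step 5**
Reactants: 12; 13 dioxygen
Product: 16 6β-hydroxy derivative of 12 (OH cis to H-5 and trans to the chloropropyl chain; both C4 epimers), via trimethylsilyl dienol ether 14 (not isolated), via silylperoxy enone 15 (not isolated)
Conditions: Me3SiOTf, Et3N, CH2Cl2, 0 °C; filtration through Celite (pentane); O2, tetraphenylporphyrin (cat.), visible light, CH2Cl2, −78 °C; PPh3, −78 °C to rt; 1 M HCl, THF, 0 °C
Reagents that add atoms: dioxygen, O=O
Why: Soft enolisation can give only the linear C9-silyloxy diene (α′ is quaternary), and dye-sensitised photooxygenation ([4+2]-type addition of singlet oxygen across C6/C9, then silyl shift and phosphine reduction) occurs on the β face opposite the axial chloropropyl chain, giving the 6β-hydroxy enone.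

**Step 6**
Reactants: 16
Product: 18 6β-hydroxy-9-oxo-11,12,13,14,15,16-hexanor-5β-labd-7-en-19,20-olide, via dilithium alkoxide enolate 17 (not isolated)
Conditions: LiN(iPr)2 (2.3 equiv), THF/DMPU, −78 °C to rt
Reagents that add atoms: none
Why: After O–H deprotonation the lactone α-H is the only acidic C–H left, and the trans ring fusion holds the chloropropyl chain axial on the lactone ring, so intramolecular enolate alkylation (6-exo-tet) closes ring A as a 1,3-diaxial bridge; C4 can only form with C3 syn to C1 and the methyl exo, from either C4 epimer.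

**Step 7**
Reactants: 18
Product: 19 6β-hydroxy-9-oxo-11,12,13,14,15,16-hexanor-5β,8βH-labdan-19,20-olide (17-methyl α)
Conditions: H2 (1 atm), [Ir(cod)(PCy3)(py)]PF6 (5 mol%), CH2Cl2, rt
Reagents that add atoms: none
Why: Hydroxyl-directed homogeneous hydrogenation (Crabtree catalyst): the allylic 6β-OH binds iridium on the β face, which is also the open face (ring A and axial C1 cover the α face), so H adds to C7 and C8 from β and gives the 8α-methyl ketone under kinetic control.

**Step 8**
Reactants: 19; 20 vinylmagnesium bromide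
Product: 21 6β,9α-dihydroxy-13,14,15,16-tetranor-5β,8βH-labd-11-en-19,20-olide
Conditions: CeCl3, CH2=CHMgBr (4 equiv), THF, −78 to 0 °C
Reagents that add atoms: vinylmagnesium bromide, C=C[Mg]Br
Why: The weakly basic organocerium reagent adds to the hindered ketone without enolising C8 (Imamoto-type 1,2-addition) from the β face, anti to the two axial α substituents (C1 on C10 and the methyl on C8), giving the 9α-hydroxy 9β-vinyl carbinol.

**Step 9**
Reactants: 21; 22 3-bromofuran-2(5H)-one
Product: 24 6β,9α-dihydroxy-5β,8βH-labd-13-ene-19,20:16,15-diolide, via B-alkyl-9-BBN adduct 23 (not isolated)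
Conditions: 9-BBN (3.5 equiv), THF, rt; then 22, Pd(dppf)Cl2 (5 mol%), AsPh3, Cs2CO3, DMF/H2O, rt
Reagents that add atoms: 3-bromofuran-2(5H)-one, O=C1OCC=C1Br
Why: Anti-Markovnikov hydroboration of the vinyl group and B-alkyl Suzuki–Miyaura coupling with the activated α-bromo butenolide form the C12–C13 bond; no stereocentre is formed.

**Step 10**
Reactants: 24; 25 triethylsilyl trifluoromethanesulfonate
Product: 26 6β,16-bis(triethylsilyloxy)-15,16-epoxy-9α-hydroxy-5β,8βH-labda-13(16),14-dien-19,20-olide
Conditions: Et3SiOTf (2.3 equiv), Et3N, CH2Cl2, −78 to 0 °C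
Reagents that add atoms: triethylsilyl trifluoromethanesulfonate, CC[Si](CC)(CC)OS(=O)(=O)C(F)(F)F
Why: Soft enolisation of the butenolide at its γ-CH2 gives the aromatic 2-silyloxyfuran (silyl dienol ether formation) and the secondary 6-OH is silylated at the same time, while the hindered tertiary 9-OH stays free.

**Step 11**
Reactants: 26
Product: 27 (13R)-9α,13-epoxy-6β-(triethylsilyloxy)-5β,8βH-labd-14-ene-19,20:16,15-diolide
Conditions: undivided cell, reticulated vitreous carbon anode, Pt cathode, LiClO4 (0.1 M), 2,6-lutidine, MeOH/CH2Cl2 1:4, constant current (8 mA, 2.2 F/mol), rt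
Reagents that add atoms: none
Why: Proposed new method: anodic dearomative spiroetherification of a 3-alkyl-2-silyloxyfuran — the silyloxyfuran is the most easily oxidised group in 26 and gives a radical cation that the tethered 9α-OH traps at C13 in a 5-exo mode (the carbon β to both oxygens, as in ketene-acetal radical cations), leaving a C16 radical stabilised by two oxygens that is oxidised again and loses the silyl group to methanol to give the lactone carbonyl and the C14=C15 enol-lactone bond; C13 is set because the bulky C16–OSiEt3 edge of the planar furan turns away from the more crowded C10 flank (C1H2 and C20H2 gauche to O9) toward the C8 flank (equatorial H), which places C16 syn to C8 (13R); the closest known reaction types are the anodic olefin coupling of enol-ether and ketene-dithioacetal radical cations with alcohols to give tetrahydrofurans and the oxidative dearomatising spiroetherification of phenols.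

**Step 12**
Reactants: 27
Product: 29 (13R)-9α,13-epoxy-6β-hydroxy-5β,8βH-labdane-19,20:16,15-diolide (target), via silyl ether 28 (not isolated)
Conditions: H2 (1 atm), 5% Rh/Al2O3, EtOAc, rt; filter; then 1 M HCl, THF, 0 °C
Reagents that add atoms: none
Why: Heterogeneous catalytic hydrogenation saturates only the enol-lactone C14=C15 bond (no stereocentre is touched, and rhodium avoids hydrogenolysis of the allylic C13–O bond), and dilute acid cleaves the triethylsilyl ether.

## Compound list

1 | (S)-(+)-carvone, (5S)-2-methyl-5-(prop-1-en-2-yl)cyclohex-2-en-1-one | CC1=CC[C@@H](CC1=O)C(C)=C | starting material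
2 | 1-chloro-3-iodopropane | ClCCCI | starting material
3 | lithium dienolate of 1 (C9–OLi, C9=C10; not isolated) | CC1=CC[C@H](C(C)=C)C=C1O[Li] | intermediate
4 | (5S,6R)-6-(3-chloropropyl)-2-methyl-5-(prop-1-en-2-yl)cyclohex-2-en-1-one | CC1=CC[C@H](C(C)=C)[C@@H](CCCCl)C1=O | intermediate
5 | paraformaldehyde (source of monomeric formaldehyde) | C=O | starting material
6 | lithium enolate of 4 (not isolated) | CC1=CC[C@H](C(C)=C)C(CCCCl)=C1O[Li] | intermediate
7 | (5R,6S)-6-(3-chloropropyl)-6-(hydroxymethyl)-2-methyl-5-(prop-1-en-2-yl)cyclohex-2-en-1-one | CC1=CC[C@H](C(C)=C)[C@](CO)(CCCCl)C1=O | intermediate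
8 | hydrogen peroxide | OO | starting material
9 | C19-(9-BBN) borane of 7 with the C20 oxygen as its 9-BBN borinate (not isolated) | CC1=CC[C@H](C(C)CB2C3CCCC2CCC3)[C@](COB2C3CCCC2CCC3)(CCCCl)C1=O | intermediate
10 | (5R,6S)-6-(3-chloropropyl)-6-(hydroxymethyl)-5-(1-hydroxypropan-2-yl)-2-methylcyclohex-2-en-1-one (both C4 epimers) | CC1=CC[C@H](C(C)CO)[C@](CO)(CCCCl)C1=O | intermediate
11 | lactol of 12 (C19 hemiacetal; not isolated) | CC1=CC[C@@H]2C(C)C(O)OC[C@@]2(CCCCl)C1=O | intermediate
12 | (4aR,8aS)-8a-(3-chloropropyl)-4,7-dimethyl-4,4a,5,8a-tetrahydro-1H-isochromene-3,8-dione (both C4 epimers) | CC1=CC[C@@H]2C(C)C(=O)OC[C@@]2(CCCCl)C1=O | intermediate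
13 | dioxygen | O=O | starting material
14 | C9 trimethylsilyl dienol ether of 12 (C6=C7, C8=C9; not isolated) | CC=1C=C[C@@H]2C(C)C(=O)OC[C@@]2(CCCCl)C=1O[Si](C)(C)C | intermediate
15 | 6β-(trimethylsilylperoxy) enone (not isolated) | CC1=C[C@@H](OO[Si](C)(C)C)[C@@H]2C(C)C(=O)OC[C@@]2(CCCCl)C1=O | intermediate
16 | 6β-hydroxy derivative of 12 (OH cis to H-5; both C4 epimers) | CC1=C[C@@H](O)[C@@H]2C(C)C(=O)OC[C@@]2(CCCCl)C1=O | intermediate
17 | dilithium 6-alkoxide lactone enolate of 16 (not isolated) | CC1=C[C@@H](O[Li])[C@@H]2C(C)=C(O[Li])OC[C@@]2(CCCCl)C1=O | intermediate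
18 | 6β-hydroxy-9-oxo-11,12,13,14,15,16-hexanor-5β-labd-7-en-19,20-olide | CC1=C[C@@H](O)[C@@H]2[C@@]3(C)C(=O)OC[C@@]2(CCC3)C1=O | intermediate
19 | 6β-hydroxy-9-oxo-11,12,13,14,15,16-hexanor-5β,8βH-labdan-19,20-olide | C[C@@H]1C[C@@H](O)[C@@H]2[C@@]3(C)C(=O)OC[C@@]2(CCC3)C1=O | intermediate
20 | vinylmagnesium bromide | C=C[Mg]Br | starting material
21 | 6β,9α-dihydroxy-13,14,15,16-tetranor-5β,8βH-labd-11-en-19,20-olide | C[C@@H]1C[C@@H](O)[C@@H]2[C@@]3(C)C(=O)OC[C@@]2(CCC3)[C@@]1(O)C=C | intermediate
22 | 3-bromofuran-2(5H)-one | O=C1OCC=C1Br | starting material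
23 | C12-(9-BBN) borane of 21 with the 6-oxygen as its 9-BBN borinate (not isolated) | C[C@@H]1C[C@@H](OB4C5CCCC4CCC5)[C@@H]2[C@@]3(C)C(=O)OC[C@@]2(CCC3)[C@@]1(O)CCB1C2CCCC1CCC2 | intermediate
24 | 6β,9α-dihydroxy-5β,8βH-labd-13-ene-19,20:16,15-diolide | C[C@@H]1C[C@@H](O)[C@@H]2[C@@]3(C)C(=O)OC[C@@]2(CCC3)[C@@]1(O)CCC1=CCOC1=O | intermediate
25 | triethylsilyl trifluoromethanesulfonate | CC[Si](CC)(CC)OS(=O)(=O)C(F)(F)F | starting material
26 | 6β,16-bis(triethylsilyloxy)-15,16-epoxy-9α-hydroxy-5β,8βH-labda-13(16),14-dien-19,20-olide | C[C@@H]1C[C@@H](O[Si](CC)(CC)CC)[C@@H]2[C@@]3(C)C(=O)OC[C@@]2(CCC3)[C@@]1(O)CCc1ccoc1O[Si](CC)(CC)CC | intermediate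
27 | (13R)-9α,13-epoxy-6β-(triethylsilyloxy)-5β,8βH-labd-14-ene-19,20:16,15-diolide | C[C@@H]1C[C@@H](O[Si](CC)(CC)CC)[C@@H]2[C@@]3(C)C(=O)OC[C@@]2(CCC3)[C@@]12CC[C@]1(C=COC1=O)O2 | intermediate
28 | (13R)-9α,13-epoxy-6β-(triethylsilyloxy)-5β,8βH-labdane-19,20:16,15-diolide (not isolated) | C[C@@H]1C[C@@H](O[Si](CC)(CC)CC)[C@@H]2[C@@]3(C)C(=O)OC[C@@]2(CCC3)[C@@]12CC[C@]1(CCOC1=O)O2 | intermediate
29 | (13R)-9α,13-epoxy-6β-hydroxy-5β,8βH-labdane-19,20:16,15-diolide (CNP0393616.2) | C[C@@H]1C[C@@H](O)[C@H]2[C@]3(CCC[C@]2(C)C(=O)OC3)[C@@]12CC[C@]1(CCOC1=O)O2 | target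

## Step count and risks

Total steps: 12. Longest linear sequence: 12 (from 1; the other carbon inputs 2, 5, 20 and 22 are purchased).

**Step 11 (the new anodic spiroetherification).** Risks are dimerisation or solvolysis of the silyloxyfuran radical cation, attack at C16 instead of C13, or the wrong C13 epimer. The fallback uses known reactions and sets out from 26. Dimethyldioxirane (acetone, −78 °C) oxidises the silyloxyfuran to the 15-hydroxy butenolide F1 with loss of the furan silyl group. A catalytic amine base (Et3N or DBU, CH2Cl2) opens it to the (Z)-4-oxo-enoate, whose enal β-carbon C13 takes up the 9α-OH in a 5-exo oxa-Michael addition to give the spiro lactol F2. NaBH4 (MeOH, 0 °C) reduces the masked C15 aldehyde to the hydroxy acid F3, and acidification closes the γ-lactone to 28, where the route is rejoined at the acid stage of step 12. C13 is then under reversible-Michael control and any epimer is separated at 28.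

**Step 7 (directed hydrogenation).** It must give the less stable, epimerisable 8α-methyl ketone (methyl axial and syn to C1); the risks are slow reduction of the enone or α-face addition. The fallback sets out from 18 and replaces hydrogenation by hydride conjugate reduction with kinetic protonation. K[HB(sBu)3] (2.2 equiv, THF, −78 °C) adds hydride 1,4 to the β-unsubstituted enone to give the dipotassium alkoxide enolate F4. This is protonated at −78 °C by 2,6-di-tert-butyl-4-methylphenol on the open β face of C8, returning to the route at 19.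

**Step 9 (sp3–sp2 Suzuki coupling).** The bromobutenolide is base-labile and the substrate carries two free hydroxyls. The fallback sets out from 19 and changes the disconnection to olefin metathesis. CH2=CHCH2MgBr with CeCl3 (THF, −78 °C) gives the 9β-allyl carbinol F5. Cross-metathesis with α-methylene-γ-butyrolactone (second-generation Hoveyda–Grubbs catalyst, RuCl2(H2IMes)(=CH-C6H4-2-OiPr), CH2Cl2, 40 °C) gives the (E)-alkylidene lactone F6 with loss of ethene. RhCl3·3H2O (EtOH, 70 °C) moves the exocyclic double bond into the ring to give butenolide 24, where the route is rejoined.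

## Further compounds

F1 | step 11 | 9α,15-dihydroxy-6β-(triethylsilyloxy)-5β,8βH-labd-13-ene-19,20:16,15-diolide (C15 epimers) | C[C@@H]1C[C@@H](O[Si](CC)(CC)CC)[C@@H]2[C@@]3(C)C(=O)OC[C@@]2(CCC3)[C@@]1(O)CCC1=CC(O)OC1=O
F2 | step 11 | (13R)-9α,13-epoxy-15-hydroxy-6β-(triethylsilyloxy)-5β,8βH-labdane-19,20:16,15-diolide (C15 epimers) | C[C@@H]1C[C@@H](O[Si](CC)(CC)CC)[C@@H]2[C@@]3(C)C(=O)OC[C@@]2(CCC3)[C@@]12CC[C@]1(CC(O)OC1=O)O2
F3 | step 11 | (13R)-9α,13-epoxy-15-hydroxy-6β-(triethylsilyloxy)-5β,8βH-labdan-19,20-olid-16-oic acid | C[C@@H]1C[C@@H](O[Si](CC)(CC)CC)[C@@H]2[C@@]3(C)C(=O)OC[C@@]2(CCC3)[C@@]12CC[C@@](CCO)(C(=O)O)O2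
F4 | step 7 | dipotassium 6β-alkoxide C8=C9 enolate of the hexanor lactone | CC=1C[C@@H](O[K])[C@@H]2[C@@]3(C)C(=O)OC[C@@]2(CCC3)C=1O[K]
F5 | step 9 | 6β,9α-dihydroxy-14,15,16-trinor-5β,8βH-labd-12-en-19,20-olide (9β-allyl carbinol) | C[C@@H]1C[C@@H](O)[C@@H]2[C@@]3(C)C(=O)OC[C@@]2(CCC3)[C@@]1(O)CC=C
F6 | step 9 | (12E)-6β,9α-dihydroxy-5β,8βH-labd-12-ene-19,20:16,15-diolide | C[C@@H]1C[C@@H](O)[C@@H]2[C@@]3(C)C(=O)OC[C@@]2(CCC3)[C@@]1(O)C/C=C1\CCOC1=O
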